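**Retrosynthetic overview**
1. Target 20 ⇐ SeO2 allylic oxidation of isopropenyl lactone 19 ⇐ Horner–Wadsworth–Emmons methylenation of α-phosphono lactone 18, whose γ-lactone closes last onto the C8 hydroxyl.
2. C6–O and C8–O come from the two carbonyls of a masked cyclohexane-1,3-dione, reduced one after the other from the face opposite the axial C10 methyl; the C7 side chain arrives by cross-coupling on an α-iodo vinylogous ester, the oxirane from a C1 aldehyde.
3. The vinylogous ester ⇐ bicyclic ketal 5 (6-oxabicyclo[3.2.1]octene), whose oxygen bridge forces the C5 isopropenyl group trans to C1.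
4. Key disconnection: 5 ⇐ achiral, mirror-symmetric bis(enol ether) alcohol 3 by catalytic enantioselective hydroxyl-directed epoxidation with transannular ketalisation (sets C8, C9, C10 in one step).
5. 3 ⇐ 3,5-dimethoxybenzoic acid by Birch reductive methylation; ring order: carbocycle (from the arene) → temporary oxa-bridge → oxirane → γ-lactone.

**Conventions and assumptions**
- Ring carbons carry elemane locants: C10 (quaternary, CH3 and C1), C5, C6, C7, C8, C9. β = the face of the C10 methyl; α = the face of the C10–C1 bond. The target is 5β-(3-oxoprop-1-en-2-yl), 6β-OAng, 7β-C11, 8β-O, 9α-OAng, (1R)-oxirane (Ang = angeloyl, (Z)-2-methylbut-2-enoyl).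
- Assumption: numbered compounds are substrates, intermediates and the target; reagents that contribute atoms are given by name and SMILES in each step.
- The enantiomer of the ligand in step 3 is chosen so that 5 is formed as drawn.

**Route**

Step 1
Reactants: 1 3,5-dimethoxybenzoic acid
Product: 2 3,5-dimethoxy-1-methylcyclohexa-2,5-diene-1-carboxylic acid
Conditions: Li (3 equiv), NH3(l)/THF, −78 °C; MeI, −78 °C to rt; aq. HCl
Reagents that add atoms: iodomethane, CI
Why: Birch reductive alkylation, in which the 1,4-dihydrobenzoate dianion is C-methylated at the carboxylate-bearing carbon to give an achiral, mirror-symmetric diene that keeps both methoxy groups as enol ethers (no stereocentre yet).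

Step 2
Reactants: 2 3,5-dimethoxy-1-methylcyclohexa-2,5-diene-1-carboxylic acid
Product: 3 (3,5-dimethoxy-1-methylcyclohexa-2,5-dien-1-yl)methanol
Conditions: LiAlH4, THF, 0 °C to reflux; basic (Fieser) work-up
Reagents that add atoms: none
Why: LiAlH4 reduction of the acid to the primary alcohol leaves the base-stable enol ethers intact and installs the hydroxyl that directs and tethers the next step.

Step 3
Reactants: 3 (3,5-dimethoxy-1-methylcyclohexa-2,5-dien-1-yl)methanol
Product: 5 3,5-dimethoxy-1-methyl-6-oxabicyclo[3.2.1]oct-2-en-8-ol (8-OH syn to the O6–C7 bridge), via epoxy ether 4 (not isolated)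
Conditions: VO(OiPr)3 (2 mol %), trans-N,N′-(cyclohexane-1,2-diyl)bis(N-hydroxy-2,2-diphenylacetamide) (4 mol %, enantiomer as required for 5), cumene hydroperoxide (1.05 equiv), 4 Å MS, toluene, −20 to 0 °C
Reagents that add atoms: cumene hydroperoxide, CC(C)(OO)c1ccccc1
Why: Proposed new method: the vanadium alkoxide of the homoallylic alcohol delivers oxygen to the CH2OH face of one of the two enantiotopic enol ethers, the arm being chosen by the C2-symmetric bis-hydroxamate ligand (closest known chemistry: vanadium-catalysed asymmetric epoxidation and desymmetrisation of homoallylic alcohols), and the labile 2-methoxyoxirane opens to an oxocarbenium ion that the same CH2OH traps across the ring, fixing C10, C9 (O cis to C1) and the ketal carbon C8 at once.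

Step 4
Reactants: 5 3,5-dimethoxy-1-methyl-6-oxabicyclo[3.2.1]oct-2-en-8-ol
Product: 6 3,5-dimethoxy-1-methyl-6-oxabicyclo[3.2.1]oct-2-en-8-yl (Z)-2-methylbut-2-enoate
Conditions: LiN(SiMe3)2 (1.1 equiv), THF, −78 °C; angelic anhydride (1.3 equiv), −78 to 0 °C; aq. NH4Cl
Reagents that add atoms: angelic anhydride, C/C=C(/C)C(=O)OC(=O)/C(C)=C\C
Why: O-acylation of the lithium alkoxide with the anhydride installs the C9 angelate without Z-to-E isomerisation and removes the only free hydroxyl before the Lewis-acid step.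

Step 5
Reactants: 6 3,5-dimethoxy-1-methyl-6-oxabicyclo[3.2.1]oct-2-en-8-yl (Z)-2-methylbut-2-enoate
Product: 9 6-(hydroxymethyl)-2-methoxy-6-methyl-4-oxo-5-(prop-1-en-2-yl)cyclohex-2-en-1-yl (Z)-2-methylbut-2-enoate, via silyl carbinol 7 (not isolated), via bicyclic ketone 8 (not isolated)
Conditions: 1-(trimethylsilyl)propan-2-one (3 equiv), BF3·OEt2 (2.5 equiv), CH2Cl2, −78 to 0 °C; H2O; then CSA (10 mol %), CH2Cl2, 23 °C
Reagents that add atoms: 1-(trimethylsilyl)propan-2-one, CC(=O)C[Si](C)(C)C; water, O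
Why: Proposed new method: the remaining enol ether attacks the BF3-activated α-silyl ketone at C5 from the exo face (anti to the O–CH2 bridge, hence trans to C1 and cis to the C10 methyl), the β-hydroxysilane undergoes acid-mediated Peterson elimination to the isopropenyl group, and acid-catalysed β-elimination of the ketal oxygen (retro-oxa-Michael) opens the bicycle to the vinylogous ester, the closest known chemistry being the Mukaiyama aldol of enol ethers and the Peterson olefination of α-silyl ketone adducts.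

Step 6
Reactants: 9 6-(hydroxymethyl)-2-methoxy-6-methyl-4-oxo-5-(prop-1-en-2-yl)cyclohex-2-en-1-yl (Z)-2-methylbut-2-enoate
Product: 10 6-formyl-2-methoxy-6-methyl-4-oxo-5-(prop-1-en-2-yl)cyclohex-2-en-1-yl (Z)-2-methylbut-2-enoate
Conditions: Dess–Martin periodinane, NaHCO3, CH2Cl2, 0 to 23 °C
Reagents that add atoms: none
Why: Dess–Martin oxidation of the only free (neopentyl primary) alcohol gives a non-enolisable aldehyde and drains any ring-closed ketal form of 9.

Step 7
Reactants: 10 6-formyl-2-methoxy-6-methyl-4-oxo-5-(prop-1-en-2-yl)cyclohex-2-en-1-yl (Z)-2-methylbut-2-enoate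
Product: 11 2-methoxy-6-methyl-6-[(2R)-oxiran-2-yl]-4-oxo-5-(prop-1-en-2-yl)cyclohex-2-en-1-yl (Z)-2-methylbut-2-enoate
Conditions: Me3S+ I− (1.3 equiv), KN(SiMe3)2 (1.2 equiv), THF, −20 °C; then 10, −78 to 0 °C
Reagents that add atoms: trimethylsulfonium iodide, C[S+](C)C.[I-]
Why: Corey–Chaykovsky methylene transfer with a non-chelating sulfonium ylide, in which Felkin–Anh attack anti to the C10–C9 bond (the branch carrying the bulky angeloyloxy group) with the C10 methyl flanking the trajectory gives the (R)-oxirane.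

Step 8
Reactants: 11 2-methoxy-6-methyl-6-[(2R)-oxiran-2-yl]-4-oxo-5-(prop-1-en-2-yl)cyclohex-2-en-1-yl (Z)-2-methylbut-2-enoate
Product: 12 3-iodo-2-methoxy-6-methyl-6-[(2R)-oxiran-2-yl]-4-oxo-5-(prop-1-en-2-yl)cyclohex-2-en-1-yl (Z)-2-methylbut-2-enoate
Conditions: N-iodosuccinimide (1.2 equiv), MeCN, 0 to 23 °C, dark
Reagents that add atoms: N-iodosuccinimide, O=C1CCC(=O)N1I
Why: Electrophilic α-iodination of the vinylogous ester at its nucleophilic α-carbon (C7), the other alkenes being less electron-rich or ester-conjugated.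

Step 9
Reactants: 12 3-iodo-2-methoxy-6-methyl-6-[(2R)-oxiran-2-yl]-4-oxo-5-(prop-1-en-2-yl)cyclohex-2-en-1-yl (Z)-2-methylbut-2-enoate
Product: 13 3-[1-(dimethoxyphosphoryl)-2-methoxy-2-oxoethyl]-2-methoxy-6-methyl-6-[(2R)-oxiran-2-yl]-4-oxo-5-(prop-1-en-2-yl)cyclohex-2-en-1-yl (Z)-2-methylbut-2-enoate
Conditions: (MeO)2P(O)CH2CO2Me (1.5 equiv), K3PO4 (2 equiv), Pd2(dba)3 (2.5 mol %), P(t-Bu)3·HBF4 (10 mol %), toluene, 60 °C
Reagents that add atoms: trimethyl phosphonoacetate, COC(=O)CP(=O)(OC)OC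
Why: Palladium-catalysed α-alkenylation of a stabilised enolate (Buchwald–Hartwig-type enolate cross-coupling with an α-iodoenone) attaches C11 with its ester and phosphonate, the C11 configuration being irrelevant because it is destroyed in step 12.

Step 10
Reactants: 13 3-[1-(dimethoxyphosphoryl)-2-methoxy-2-oxoethyl]-2-methoxy-6-methyl-6-[(2R)-oxiran-2-yl]-4-oxo-5-(prop-1-en-2-yl)cyclohex-2-en-1-yl (Z)-2-methylbut-2-enoate
Product: 15 3-[1-(dimethoxyphosphoryl)-2-methoxy-2-oxoethyl]-2-methoxy-6-methyl-6-[(2R)-oxiran-2-yl]-5-(prop-1-en-2-yl)cyclohex-2-ene-1,4-diyl bis[(Z)-2-methylbut-2-enoate], via allylic alkoxide 14 (not isolated)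
Conditions: LiN(SiMe3)2 (1.05 equiv), THF, −78 °C; LiBH(s-Bu)3 (1.2 equiv), −78 °C; angelic anhydride (1.3 equiv), −78 to −20 °C; aq. NH4Cl
Reagents that add atoms: angelic anhydride, C/C=C(/C)C(=O)OC(=O)/C(C)=C\C
Why: With the acidic C11–H masked as its enolate (which also stops lactonisation onto O6), the bulky hydride performs a 1,2-reduction of the C6 carbonyl from the α face because the pseudo-axial C10 methyl blocks the β face, giving the 6β-alkoxide (cis to the isopropenyl group), which is O-acylated in the same flask.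

Step 11
Reactants: 15 3-[1-(dimethoxyphosphoryl)-2-methoxy-2-oxoethyl]-2-methoxy-6-methyl-6-[(2R)-oxiran-2-yl]-5-(prop-1-en-2-yl)cyclohex-2-ene-1,4-diyl bis[(Z)-2-methylbut-2-enoate]
Product: 18 3-(dimethoxyphosphoryl)-6-methyl-6-[(2R)-oxiran-2-yl]-2-oxo-5-(prop-1-en-2-yl)octahydro-1-benzofuran-4,7-diyl bis[(Z)-2-methylbut-2-enoate] (cis-fused), via keto phosphonate 16 (not isolated), via hydroxy ester 17 (not isolated)
Conditions: 1 M HCl, THF, 0 °C, then NaHCO3; NaBH4, MeOH/THF, −40 to 0 °C; AcOH to pH 5, 23 °C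
Reagents that add atoms: water, O
Why: Enol ether hydrolysis protonates C7 from the α face (anti to the axial 6β-angelate, and giving the equatorial, thermodynamically preferred side chain), NaBH4 then attacks the C8 ketone from the α face because the 1,3-syn-axial C10 methyl and C6 angelate block the β face, and the 8β-alkoxide, cis to the C7 side chain, closes the cis-fused γ-lactone faster than it can accept the hindered angeloyl group.

Step 12
Reactants: 18 3-(dimethoxyphosphoryl)-6-methyl-6-[(2R)-oxiran-2-yl]-2-oxo-5-(prop-1-en-2-yl)octahydro-1-benzofuran-4,7-diyl bis[(Z)-2-methylbut-2-enoate]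
Product: 19 6-methyl-3-methylidene-6-[(2R)-oxiran-2-yl]-2-oxo-5-(prop-1-en-2-yl)octahydro-1-benzofuran-4,7-diyl bis[(Z)-2-methylbut-2-enoate]
Conditions: K2CO3 (2 equiv), 37% aq. HCHO (5 equiv), THF, 0 to 23 °C
Reagents that add atoms: formaldehyde, C=O
Why: Horner–Wadsworth–Emmons reaction of the α-phosphono lactone with formaldehyde under carbonate base gives the α-methylene lactone without enolising the angelates or touching the oxirane.

Step 13
Reactants: 19 6-methyl-3-methylidene-6-[(2R)-oxiran-2-yl]-2-oxo-5-(prop-1-en-2-yl)octahydro-1-benzofuran-4,7-diyl bis[(Z)-2-methylbut-2-enoate]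
Product: 20 6-methyl-3-methylidene-6-[(2R)-oxiran-2-yl]-2-oxo-5-(3-oxoprop-1-en-2-yl)octahydro-1-benzofuran-4,7-diyl bis[(Z)-2-methylbut-2-enoate] (CNP0291490.2)
Conditions: SeO2 (1.5 equiv), pyridine (2 equiv), 1,4-dioxane, 70 °C
Reagents that add atoms: selenium dioxide, O=[Se]=O
Why: Riley allylic oxidation (ene reaction then [2,3]-shift) at the methyl of the isopropenyl group, the only electron-rich alkene with an allylic C–H, carried through to the enal while the ester-conjugated alkenes stay untouched.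

**Compound list**
1 | 3,5-dimethoxybenzoic acid | COc1cc(OC)cc(c1)C(=O)O | starting material
2 | 3,5-dimethoxy-1-methylcyclohexa-2,5-diene-1-carboxylic acid (achiral) | COC1=CC(C)(C(=O)O)C=C(OC)C1 | intermediate
3 | (3,5-dimethoxy-1-methylcyclohexa-2,5-dien-1-yl)methanol (achiral) | COC1=CC(C)(CO)C=C(OC)C1 | intermediate
4 | (1,3-dimethoxy-5-methyl-7-oxabicyclo[4.1.0]hept-3-en-5-yl)methanol, oxirane oxygen syn to CH2OH | COC1=C[C@](C)(CO)[C@@H]2O[C@]2(OC)C1 | intermediate
5 | 3,5-dimethoxy-1-methyl-6-oxabicyclo[3.2.1]oct-2-en-8-ol, 8-OH syn to the O6–C7 bridge | COC1=C[C@]2(C)CO[C@](OC)(C1)[C@H]2O | intermediate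
6 | 8-O-angelate of 5 | COC1=C[C@]2(C)CO[C@](OC)(C1)[C@H]2OC(=O)/C(C)=C\C | intermediate
7 | 2-[2-hydroxy-1-(trimethylsilyl)propan-2-yl]-5-methoxy-1-methyl-3-oxo-6-oxabicyclo[3.2.1]octan-8-yl angelate, C2 substituent anti to the oxygen bridge, carbinol carbon as a mixture | O=C1C[C@@]2(OC)OC[C@](C)([C@@H]2OC(=O)/C(C)=C\C)[C@@H]1C(C)(O)C[Si](C)(C)C | intermediate
8 | 5-methoxy-1-methyl-3-oxo-2-(prop-1-en-2-yl)-6-oxabicyclo[3.2.1]octan-8-yl angelate, isopropenyl anti to the oxygen bridge | O=C1C[C@@]2(OC)OC[C@](C)([C@@H]2OC(=O)/C(C)=C\C)[C@@H]1C(C)=C | intermediate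
9 | 6-(hydroxymethyl)-2-methoxy-6-methyl-4-oxo-5-(prop-1-en-2-yl)cyclohex-2-en-1-yl angelate (9α-OAng, 5β-isopropenyl, 10β-CH3) | COC1=CC(=O)[C@@H](C(C)=C)[C@](C)(CO)[C@@H]1OC(=O)/C(C)=C\C | intermediate
10 | 6-formyl-2-methoxy-6-methyl-4-oxo-5-(prop-1-en-2-yl)cyclohex-2-en-1-yl angelate | COC1=CC(=O)[C@@H](C(C)=C)[C@](C)(C=O)[C@@H]1OC(=O)/C(C)=C\C | intermediate
11 | 2-methoxy-6-methyl-6-[(2R)-oxiran-2-yl]-4-oxo-5-(prop-1-en-2-yl)cyclohex-2-en-1-yl angelate | COC1=CC(=O)[C@@H](C(C)=C)[C@](C)([C@@H]2CO2)[C@@H]1OC(=O)/C(C)=C\C | intermediate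
12 | 3-iodo derivative of 11 | COC1=C(I)C(=O)[C@@H](C(C)=C)[C@](C)([C@@H]2CO2)[C@@H]1OC(=O)/C(C)=C\C | intermediate
13 | 3-[1-(dimethoxyphosphoryl)-2-methoxy-2-oxoethyl] derivative of 11 (C11 as a mixture) | COC1=C(C(C(=O)OC)P(=O)(OC)OC)C(=O)[C@@H](C(C)=C)[C@](C)([C@@H]2CO2)[C@@H]1OC(=O)/C(C)=C\C | intermediate
14 | 4-hydroxy compound from 13 (6β-OH, formed as its lithium alkoxide) | COC1=C(C(C(=O)OC)P(=O)(OC)OC)[C@@H](O)[C@@H](C(C)=C)[C@](C)([C@@H]2CO2)[C@@H]1OC(=O)/C(C)=C\C | intermediate
15 | 3-[1-(dimethoxyphosphoryl)-2-methoxy-2-oxoethyl]-2-methoxy-6-methyl-6-[(2R)-oxiran-2-yl]-5-(prop-1-en-2-yl)cyclohex-2-ene-1,4-diyl bis-angelate (6β,9α) | COC1=C(C(C(=O)OC)P(=O)(OC)OC)[C@@H](OC(=O)/C(C)=C\C)[C@@H](C(C)=C)[C@](C)([C@@H]2CO2)[C@@H]1OC(=O)/C(C)=C\C | intermediate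
16 | C8 ketone from 15 (7β side chain, 6β,9α-bis-angelate) | O=C1[C@@H](C(C(=O)OC)P(=O)(OC)OC)[C@@H](OC(=O)/C(C)=C\C)[C@@H](C(C)=C)[C@](C)([C@@H]2CO2)[C@@H]1OC(=O)/C(C)=C\C | intermediate
17 | 8β-alcohol from 16 | O[C@H]1[C@@H](C(C(=O)OC)P(=O)(OC)OC)[C@@H](OC(=O)/C(C)=C\C)[C@@H](C(C)=C)[C@](C)([C@@H]2CO2)[C@@H]1OC(=O)/C(C)=C\C | intermediate
18 | 3-(dimethoxyphosphoryl)-6-methyl-6-[(2R)-oxiran-2-yl]-2-oxo-5-(prop-1-en-2-yl)octahydro-1-benzofuran-4,7-diyl bis-angelate, cis-fused | COP(=O)(OC)C1C(=O)O[C@H]2[C@@H]1[C@@H](OC(=O)/C(C)=C\C)[C@@H](C(C)=C)[C@](C)([C@@H]1CO1)[C@@H]2OC(=O)/C(C)=C\C | intermediate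
19 | 6-methyl-3-methylidene-6-[(2R)-oxiran-2-yl]-2-oxo-5-(prop-1-en-2-yl)octahydro-1-benzofuran-4,7-diyl bis-angelate | C=C1C(=O)O[C@H]2[C@@H]1[C@@H](OC(=O)/C(C)=C\C)[C@@H](C(C)=C)[C@](C)([C@@H]1CO1)[C@@H]2OC(=O)/C(C)=C\C | intermediate
20 | 6-methyl-3-methylidene-6-[(2R)-oxiran-2-yl]-2-oxo-5-(3-oxoprop-1-en-2-yl)octahydro-1-benzofuran-4,7-diyl bis-angelate (CNP0291490.2) | C=C1C(=O)O[C@H]2[C@@H]1[C@@H](OC(=O)/C(C)=C\C)[C@@H](C(=C)C=O)[C@](C)([C@@H]1CO1)[C@@H]2OC(=O)/C(C)=C\C | target

**Step count and risks**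
Total steps: 13. Longest linear sequence: 13 (fully linear, no protecting groups).

The three steps most likely to fail:

Step 3. Vanadium-catalysed asymmetric epoxidation has not been run on an enol ether arm of a prochiral diene; enantioselectivity, over-oxidation of the second arm (now homoallylic to the new C9–OH) or intermolecular trapping of the oxocarbenium ion could spoil it. The fallback breaks the symmetry by a reagent-controlled ketone reduction and lets that stereocentre choose the arm. It sets out from 2: amidation (MeNHOMe·HCl, EDC) gives the Weinreb amide F1, and ICH2Cl/MeLi·LiBr at −78 °C gives the chloromethyl ketone F2. (R)-2-Methyl-CBS-oxazaborolidine with catecholborane then gives the (R)-chlorohydrin F3, whose carbinol centre makes the two enol ethers diastereotopic. A VO(acac)2/t-BuOOH hydroxyl-directed epoxidation with transannular ketalisation gives the chloromethyl-substituted bicyclic ketal F4. Angeloylation as in step 4 gives the angelate F5, and the conditions of step 5 give the vinylogous ester chlorohydrin F6. NaH in THF at 0 °C closes the oxirane and the route is rejoined at 11, so steps 6 and 7 are not needed on this path.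

Step 5. The enol ether must add to a BF3-activated α-silyl ketone faster than the Lewis acid opens the ketal or desilylates the ketone; if the ketal opens first the exo-face control is lost. The fallback swaps the Lewis-acid aldol for a regiospecific metal enolate. It sets out from 6: NBS in wet THF (NaHCO3, 0 °C) gives the exo α-bromo ketone F7, and SmI2 in THF at −78 °C generates the samarium enolate at C5 only. This adds to 1-(trimethylsilyl)propan-2-one from the exo face to give the silyl carbinol 7, where the route is rejoined; BF3·OEt2 then CSA take 7 on to 8 and 9.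

Step 7. The Felkin–Anh preference rests on the C9 branch outranking the C5 branch as the large group, so the oxirane may form as a mixture at C1. The fallback sets C1 by reagent control and sets out from 10: in situ LiCH2Cl (ICH2Cl, MeLi·LiBr, −78 °C, AcOH quench) gives the chlorohydrin epimers F8, and Dess–Martin oxidation gives the chloromethyl ketone F9. (R)-2-Methyl-CBS-oxazaborolidine with catecholborane reduces F9 to the single (R)-chlorohydrin F6 described in the first fallback, and NaH in THF closes the oxirane to return to the route at 11.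

Further compounds
F1 | step 3 | N,3,5-trimethoxy-N,1-dimethylcyclohexa-2,5-diene-1-carboxamide | COC1=CC(C)(C(=O)N(C)OC)C=C(OC)C1
F2 | step 3 | 2-chloro-1-(3,5-dimethoxy-1-methylcyclohexa-2,5-dien-1-yl)ethan-1-one | COC1=CC(C)(C(=O)CCl)C=C(OC)C1
F3 | step 3 | (1R)-2-chloro-1-(3,5-dimethoxy-1-methylcyclohexa-2,5-dien-1-yl)ethan-1-ol | COC1=CC(C)([C@@H](O)CCl)C=C(OC)C1
F4 | step 3 | 7-(chloromethyl)-3,5-dimethoxy-1-methyl-6-oxabicyclo[3.2.1]oct-2-en-8-ol, 8-OH syn to the oxygen bridge | COC1=C[C@]2(C)[C@H](CCl)O[C@](OC)(C1)[C@H]2O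
F5 | step 3 | 7-(chloromethyl)-3,5-dimethoxy-1-methyl-6-oxabicyclo[3.2.1]oct-2-en-8-yl (Z)-2-methylbut-2-enoate | COC1=C[C@]2(C)[C@H](CCl)O[C@](OC)(C1)[C@H]2OC(=O)/C(C)=C\C
F6 | step 3 | 6-[(1R)-2-chloro-1-hydroxyethyl]-2-methoxy-6-methyl-4-oxo-5-(prop-1-en-2-yl)cyclohex-2-en-1-yl (Z)-2-methylbut-2-enoate | COC1=CC(=O)[C@@H](C(C)=C)[C@](C)([C@@H](O)CCl)[C@@H]1OC(=O)/C(C)=C\C
F7 | step 5 | 2-bromo-5-methoxy-1-methyl-3-oxo-6-oxabicyclo[3.2.1]octan-8-yl (Z)-2-methylbut-2-enoate, bromine anti to the oxygen bridge | O=C1C[C@@]2(OC)OC[C@](C)([C@@H]2OC(=O)/C(C)=C\C)[C@@H]1Br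
F8 | step 7 | 6-(2-chloro-1-hydroxyethyl)-2-methoxy-6-methyl-4-oxo-5-(prop-1-en-2-yl)cyclohex-2-en-1-yl (Z)-2-methylbut-2-enoate, both carbinol epimers | COC1=CC(=O)[C@@H](C(C)=C)[C@](C)(C(O)CCl)[C@@H]1OC(=O)/C(C)=C\C
F9 | step 7 | 6-(chloroacetyl)-2-methoxy-6-methyl-4-oxo-5-(prop-1-en-2-yl)cyclohex-2-en-1-yl (Z)-2-methylbut-2-enoate | COC1=CC(=O)[C@@H](C(C)=C)[C@](C)(C(=O)CCl)[C@@H]1OC(=O)/C(C)=C\C
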